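**Retrosynthetic overview**

1. The 1,2-dioxane is the only ring made in the route and is closed last: the O–H of a C3 hydroperoxide adds 6-endo across the (5E)-trisubstituted alkene (O–C6 bond). The cyclohexenone ring is bought as 2,6,6-trimethylcyclohex-2-en-1-one and transposed early.
2. The C3–OOH comes from the anti C3–OH by SN2 inversion; C2 and C3 come from dimethyl (S)-malate by Fráter–Seebach methylation.
3. The C4–C5 and C8–C9 bonds are made under blue light by nickel/photoredox cross-electrophile coupling of alkyl iodides with (E)-alkenyl bromides.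
4. Both (E)-trisubstituted alkenes come from one C5 unit, (3E)-4-bromo-3-methylbut-3-en-1-ol, made by zirconium-catalysed carboalumination of but-3-yn-1-ol.

Assumption: dimethyl (S)-malate, but-3-yn-1-ol, 2,6,6-trimethylcyclohex-2-en-1-one and all reagents are taken as catalogue chemicals; C1–C12 denote the dodecanoate chain of the target (C1 = ester carbon).

**Route**

Step 1
Reactants: 1 dimethyl (S)-malate
Product: 3 dimethyl (2S,3R)-2-hydroxy-3-methylbutanedioate, via dilithium alkoxide enolate 2 (not isolated)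
Conditions: LiN(iPr)2 (2.2 equiv), THF, −78 → −20 °C; MeI, −78 → −10 °C; aq. work-up
Reagents that add atoms: iodomethane, CI
Why: Fráter–Seebach alkylation; the chelated dilithium alkoxide enolate is methylated on the face away from the ester on the carbinol carbon, so the bought (S) centre sets the new methyl centre anti (about 9:1, minor isomer removed on silica).

Step 2
Reactants: 3 dimethyl (2S,3R)-2-hydroxy-3-methylbutanedioate
Product: 4 methyl (2R,3S)-3,4-dihydroxy-2-methylbutanoate
Conditions: BH3·SMe2 (1.05 equiv), NaBH4 (5 mol%), THF, 0 °C → rt; MeOH quench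
Reagents that add atoms: none
Why: Hydroxyl-directed chemoselective borane reduction; the alkoxyborane formed at the free OH reduces only the neighbouring α-hydroxy ester and leaves the other ester and both stereocentres untouched.

Step 3
Reactants: 4 methyl (2R,3S)-3,4-dihydroxy-2-methylbutanoate
Product: 5 methyl (2R,3S)-3-hydroxy-4-iodo-2-methylbutanoate
Conditions: I2 (1.1 equiv), PPh3 (1.1 equiv), imidazole (1.5 equiv), CH2Cl2, 0 °C
Reagents that add atoms: iodine, II
Why: Appel-type iodination is selective for the primary hydroxyl; C3 is not touched.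

Step 4
Reactants: 6 but-3-yn-1-ol
Product: 8 (3E)-4-bromo-3-methylbut-3-en-1-ol, via alkenylalane 7 (not isolated)
Conditions: Me3Al (3 equiv), Cp2ZrCl2 (25 mol%), CH2Cl2, 0 °C → rt; then N-bromosuccinimide, THF, −30 °C
Reagents that add atoms: trimethylaluminium, C[Al](C)C; N-bromosuccinimide, O=C1CCC(=O)N1Br
Why: Negishi zirconium-catalysed carboalumination adds methyl and aluminium syn across the alkyne (methyl to the internal carbon) and bromodealumination goes with retention, giving the (E)-alkenyl bromide.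

Step 5
Reactants: 5 methyl (2R,3S)-3-hydroxy-4-iodo-2-methylbutanoate, 8 (3E)-4-bromo-3-methylbut-3-en-1-ol
Product: 9 methyl (2R,3R,5E)-3,8-dihydroxy-2,6-dimethyloct-5-enoate
Conditions: [Ir(dF(CF3)ppy)2(dtbbpy)]PF6 (1 mol%), NiCl2·(MeOCH2CH2OMe) (5 mol%), 4,4'-di-tert-butyl-2,2'-bipyridine (6 mol%), (Me3Si)3SiH (1.2 equiv), 2,6-lutidine (2 equiv), DME, blue LEDs (450 nm), rt; 5 in 1.5-fold excess
Reagents that add atoms: none
Why: Silyl-radical nickel/photoredox cross-electrophile coupling; the photogenerated silyl radical abstracts iodine from 5, nickel inserts into the alkenyl C–Br bond of 8, and C4–C5 forms with retention of E geometry under neutral conditions that spare the free hydroxyls, the ester and both stereocentres (C3 becomes R only through a priority change).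

Step 6
Reactants: 9 methyl (2R,3R,5E)-3,8-dihydroxy-2,6-dimethyloct-5-enoate
Product: 10 methyl (2R,3R,5E)-3-hydroxy-8-iodo-2,6-dimethyloct-5-enoate
Conditions: I2 (1.05 equiv), PPh3 (1.05 equiv), imidazole (1.5 equiv), CH2Cl2, 0 °C
Reagents that add atoms: iodine, II
Why: Appel iodination of the unhindered primary alcohol is much faster than that of the branched secondary C3–OH.

Step 7
Reactants: 8 (3E)-4-bromo-3-methylbut-3-en-1-ol
Product: 11 (1E)-1-bromo-4-iodo-2-methylbut-1-ene
Conditions: I2 (1.1 equiv), PPh3 (1.1 equiv), imidazole (1.5 equiv), CH2Cl2, 0 °C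
Reagents that add atoms: iodine, II
Why: Appel iodination; the alkene geometry is not affected.

Step 8
Reactants: 11 (1E)-1-bromo-4-iodo-2-methylbut-1-ene, 12 2,6,6-trimethylcyclohex-2-en-1-one
Product: 14 1-[(3E)-4-bromo-3-methylbut-3-en-1-yl]-2,6,6-trimethylcyclohex-2-en-1-ol, via alkylmagnesium iodide 13 (not isolated)
Conditions: Mg turnings, Et2O, 0 °C → rt; then 12, LaCl3·2LiCl (0.3 equiv), THF, −78 → 0 °C; aq. work-up
Reagents that add atoms: none
Why: Chemoselective Grignard formation at the C(sp3)–I bond (the alkenyl bromide does not insert magnesium in ether) followed by lanthanum-assisted 1,2-addition to the hindered enone; the new carbinol centre is racemic and is erased in step 9.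

Step 9
Reactants: 14 1-[(3E)-4-bromo-3-methylbut-3-en-1-yl]-2,6,6-trimethylcyclohex-2-en-1-ol
Product: 15 3-[(3E)-4-bromo-3-methylbut-3-en-1-yl]-2,4,4-trimethylcyclohex-2-en-1-one
Conditions: pyridinium chlorochromate [C5H5NH][CrO3Cl] (2.5 equiv), 4 Å sieves, CH2Cl2, rt
Reagents that add atoms: pyridinium chlorochromate, [O-][Cr](=O)(=O)Cl.c1cc[nH+]cc1
Why: Dauben oxidative 1,3-transposition; [3,3] shift of the tertiary allylic chromate ester and oxidation give the 3-alkyl-2,4,4-trimethyl enone of the target.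

Step 10
Reactants: 10 methyl (2R,3R,5E)-3-hydroxy-8-iodo-2,6-dimethyloct-5-enoate, 15 3-[(3E)-4-bromo-3-methylbut-3-en-1-yl]-2,4,4-trimethylcyclohex-2-en-1-one
Product: 16 methyl (2R,3R,5E,9E)-3-hydroxy-2,6,10-trimethyl-12-(2,6,6-trimethyl-3-oxocyclohex-1-en-1-yl)dodeca-5,9-dienoate
Conditions: [Ir(dF(CF3)ppy)2(dtbbpy)]PF6 (1 mol%), NiCl2·(MeOCH2CH2OMe) (5 mol%), 4,4'-di-tert-butyl-2,2'-bipyridine (6 mol%), (Me3Si)3SiH (1.2 equiv), 2,6-lutidine (2 equiv), DME, blue LEDs (450 nm), rt
Reagents that add atoms: none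
Why: The same nickel/photoredox cross-electrophile coupling forms C8–C9; the silyl radical takes iodine from the alkyl iodide far faster than bromine from the alkenyl bromide, nickel couples with retention of E geometry, and the hindered tetrasubstituted enone, the ester and the free C3–OH are tolerated.

Step 11
Reactants: 16 methyl (2R,3R,5E,9E)-3-hydroxy-2,6,10-trimethyl-12-(2,6,6-trimethyl-3-oxocyclohex-1-en-1-yl)dodeca-5,9-dienoate
Product: 18 methyl (2R,3S,5E,9E)-3-hydroperoxy-2,6,10-trimethyl-12-(2,6,6-trimethyl-3-oxocyclohex-1-en-1-yl)dodeca-5,9-dienoate, via C3 triflate 17 (not isolated)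
Conditions: Tf2O (1.2 equiv), 2,6-lutidine (2.5 equiv), CH2Cl2, −78 °C; then anhydrous H2O2 (20 equiv, about 3 M in Et2O), −78 → 0 °C
Reagents that add atoms: hydrogen peroxide, OO
Why: SN2 perhydrolysis of a secondary triflate; the α-effect nucleophile H2O2 displaces triflate with inversion, turning the anti (3R) alcohol into the syn (3S) hydroperoxide, while low temperature and the absence of strong base hold back elimination to the enoate and participation by the homoallylic alkene.

Step 12
Reactants: 18 methyl (2R,3S,5E,9E)-3-hydroperoxy-2,6,10-trimethyl-12-(2,6,6-trimethyl-3-oxocyclohex-1-en-1-yl)dodeca-5,9-dienoate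
Product: 19 methyl (2R)-2-[(3S,6R)-6-methyl-6-[(3E)-4-methyl-6-(2,6,6-trimethyl-3-oxocyclohex-1-en-1-yl)hex-3-en-1-yl]-1,2-dioxan-3-yl]propanoate
Conditions: HNTf2 (5 mol%), toluene, −60 → −30 °C; Et3N quench
Reagents that add atoms: none
Why: Proposed new method: a weakly coordinating Brønsted acid protonates C5 of the (5E)-alkene while the terminal oxygen of the C3 hydroperoxide adds anti to C6 (6-endo, Markovnikov) through a chair transition state in which the C3 substituent and the C7 chain (trans to C4 on the alkene) are equatorial and the C6 methyl (cis to C4) is axial, so the bought C3 centre and the E geometry together give (6R) with the methyl cis to the propanoate; only O–H adds, so the O–O bond is kept, and the pendant nucleophile makes this alkene react faster than the remote C9=C10 alkene; the closest known reaction types are Brønsted acid-catalysed intramolecular hydroalkoxylation of unactivated alkenes and cycloperoxymercuration or cycloperoxyiodination of unsaturated hydroperoxides, whereas a catalytic proton-initiated cycloisomerisation of a hydroperoxy alkene to a 1,2-dioxane is, to my knowledge, unreported.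

**Compound list**

1 | dimethyl (2S)-2-hydroxybutanedioate (dimethyl (S)-malate) | COC(=O)C[C@H](O)C(=O)OC | starting material
2 | dilithium alkoxide enolate of 1 (C2–OLi and lithium enolate of the C4 ester) | COC(O[Li])=C[C@H](O[Li])C(=O)OC | intermediate
3 | dimethyl (2S,3R)-2-hydroxy-3-methylbutanedioate | COC(=O)[C@H](C)[C@H](O)C(=O)OC | intermediate
4 | methyl (2R,3S)-3,4-dihydroxy-2-methylbutanoate | COC(=O)[C@H](C)[C@H](O)CO | intermediate
5 | methyl (2R,3S)-3-hydroxy-4-iodo-2-methylbutanoate | COC(=O)[C@H](C)[C@H](O)CI | intermediate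
6 | but-3-yn-1-ol | C#CCCO | starting material
7 | [(1E)-4-(dimethylalumanyloxy)-2-methylbut-1-en-1-yl]dimethylalumane | C[Al](C)/C=C(\C)CCO[Al](C)C | intermediate
8 | (3E)-4-bromo-3-methylbut-3-en-1-ol | Br/C=C(\C)CCO | intermediate
9 | methyl (2R,3R,5E)-3,8-dihydroxy-2,6-dimethyloct-5-enoate | COC(=O)[C@H](C)[C@H](O)C/C=C(\C)CCO | intermediate
10 | methyl (2R,3R,5E)-3-hydroxy-8-iodo-2,6-dimethyloct-5-enoate | COC(=O)[C@H](C)[C@H](O)C/C=C(\C)CCI | intermediate
11 | (1E)-1-bromo-4-iodo-2-methylbut-1-ene | Br/C=C(\C)CCI | intermediate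
12 | 2,6,6-trimethylcyclohex-2-en-1-one | CC1=CCCC(C)(C)C1=O | starting material
13 | [(3E)-4-bromo-3-methylbut-3-en-1-yl]magnesium iodide | Br/C=C(\C)CC[Mg]I | intermediate
14 | 1-[(3E)-4-bromo-3-methylbut-3-en-1-yl]-2,6,6-trimethylcyclohex-2-en-1-ol (racemic at the carbinol carbon) | CC1=CCCC(C)(C)C1(O)CC/C(C)=C/Br | intermediate
15 | 3-[(3E)-4-bromo-3-methylbut-3-en-1-yl]-2,4,4-trimethylcyclohex-2-en-1-one | CC1=C(CC/C(C)=C/Br)C(C)(C)CCC1=O | intermediate
16 | methyl (2R,3R,5E,9E)-3-hydroxy-2,6,10-trimethyl-12-(2,6,6-trimethyl-3-oxocyclohex-1-en-1-yl)dodeca-5,9-dienoate | COC(=O)[C@H](C)[C@H](O)C/C=C(\C)CC/C=C(\C)CCC1=C(C)C(=O)CCC1(C)C | intermediate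
17 | methyl (2R,3R,5E,9E)-2,6,10-trimethyl-3-[(trifluoromethanesulfonyl)oxy]-12-(2,6,6-trimethyl-3-oxocyclohex-1-en-1-yl)dodeca-5,9-dienoate | COC(=O)[C@H](C)[C@H](OS(=O)(=O)C(F)(F)F)C/C=C(\C)CC/C=C(\C)CCC1=C(C)C(=O)CCC1(C)C | intermediate
18 | methyl (2R,3S,5E,9E)-3-hydroperoxy-2,6,10-trimethyl-12-(2,6,6-trimethyl-3-oxocyclohex-1-en-1-yl)dodeca-5,9-dienoate | COC(=O)[C@H](C)[C@@H](OO)C/C=C(\C)CC/C=C(\C)CCC1=C(C)C(=O)CCC1(C)C | intermediate
19 | methyl (2R)-2-[(3S,6R)-6-methyl-6-[(3E)-4-methyl-6-(2,6,6-trimethyl-3-oxocyclohex-1-en-1-yl)hex-3-en-1-yl]-1,2-dioxan-3-yl]propanoate | COC(=O)[C@H](C)[C@@H]1CC[C@@](C)(CC/C=C(\C)CCC2=C(C)C(=O)CCC2(C)C)OO1 | target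

**Step count**

Total: 12 steps. Longest linear sequence: 8 steps (1, 2, 3, 5, 6, 10, 11, 12).

**Steps most likely to fail, with fallbacks**

Step 12 (the proposed new cycloisomerisation). The risks are loss of stereospecificity if a free C6 cation forms or the tertiary C6–O bond re-ionises, proton-induced isomerisation of the C9=C10 alkene, and acid decomposition of the hydroperoxide. The fallback is known chemistry and sets out from 18. Cycloperoxyiodination with N-iodosuccinimide (CH2Cl2, −30 °C, dark) is reversible at the remote alkene and is captured irreversibly by the hydroperoxide in an anti 6-endo addition, giving methyl (2R)-2-[(3S,5S,6R)-5-iodo-6-methyl-6-[(3E)-4-methyl-6-(2,6,6-trimethyl-3-oxocyclohex-1-en-1-yl)hex-3-en-1-yl]-1,2-dioxan-3-yl]propanoate F1. Radical deiodination with Bu3SnH (0.5 M, Et3B/air, toluene, −20 °C), where the high hydride concentration outruns fragmentation of the β-peroxy radical, comes back to the route at 19.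

Step 11 (hydroperoxide by SN2). The risks are elimination to the 2-methyl-2-enoate and alkene-assisted ionisation of the homoallylic triflate, which would erode the inversion. The fallback sets out from 16 and passes through triflate 17 at −78 °C. The triflate is alkylated with the potassium salt of 2-methoxypropan-2-yl hydroperoxide (hydroperoxide made by ozonolysis of 2,3-dimethylbut-2-ene in methanol; KOtBu, THF, −78 °C), an anionic protected peroxide that reacts by fast SN2 before ionisation can compete. This gives methyl (2R,3S,5E,9E)-3-[(2-methoxypropan-2-yl)peroxy]-2,6,10-trimethyl-12-(2,6,6-trimethyl-3-oxocyclohex-1-en-1-yl)dodeca-5,9-dienoate F2. Mild acid (AcOH/H2O/THF, rt) unmasks the hydroperoxide and comes back to the route at 18.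

Step 10 (photochemical union of the two advanced pieces). The risks are hydrodehalogenation of either partner and slow coupling at the hindered alkenyl bromide when the partners are used 1:1. The fallback replaces the radical coupling by a polar organozinc coupling and sets out from 10. Silylation (Et3SiCl, imidazole, CH2Cl2) gives methyl (2R,3R,5E)-8-iodo-2,6-dimethyl-3-[(triethylsilyl)oxy]oct-5-enoate F3. Zinc insertion (Zn dust, LiCl, THF, rt) gives [(3E,6R,7R)-8-methoxy-3,7-dimethyl-8-oxo-6-[(triethylsilyl)oxy]oct-3-en-1-yl]zinc iodide F4. Negishi coupling with 15 (PdCl2(dppf) 3 mol%, THF, 40 °C) gives methyl (2R,3R,5E,9E)-2,6,10-trimethyl-3-[(triethylsilyl)oxy]-12-(2,6,6-trimethyl-3-oxocyclohex-1-en-1-yl)dodeca-5,9-dienoate F5. Desilylation (HF·pyridine, THF, 0 °C) comes back to the route at 16.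

**Further compounds**

F1 | step 12 | methyl (2R)-2-[(3S,5S,6R)-5-iodo-6-methyl-6-[(3E)-4-methyl-6-(2,6,6-trimethyl-3-oxocyclohex-1-en-1-yl)hex-3-en-1-yl]-1,2-dioxan-3-yl]propanoate | COC(=O)[C@H](C)[C@@H]1C[C@H](I)[C@@](C)(CC/C=C(\C)CCC2=C(C)C(=O)CCC2(C)C)OO1
F2 | step 11 | methyl (2R,3S,5E,9E)-3-[(2-methoxypropan-2-yl)peroxy]-2,6,10-trimethyl-12-(2,6,6-trimethyl-3-oxocyclohex-1-en-1-yl)dodeca-5,9-dienoate | COC(=O)[C@H](C)[C@@H](OOC(C)(C)OC)C/C=C(\C)CC/C=C(\C)CCC1=C(C)C(=O)CCC1(C)C
F3 | step 10 | methyl (2R,3R,5E)-8-iodo-2,6-dimethyl-3-[(triethylsilyl)oxy]oct-5-enoate | COC(=O)[C@H](C)[C@H](O[Si](CC)(CC)CC)C/C=C(\C)CCI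
F4 | step 10 | [(3E,6R,7R)-8-methoxy-3,7-dimethyl-8-oxo-6-[(triethylsilyl)oxy]oct-3-en-1-yl]zinc iodide | COC(=O)[C@H](C)[C@H](O[Si](CC)(CC)CC)C/C=C(\C)CC[Zn]I
F5 | step 10 | methyl (2R,3R,5E,9E)-2,6,10-trimethyl-3-[(triethylsilyl)oxy]-12-(2,6,6-trimethyl-3-oxocyclohex-1-en-1-yl)dodeca-5,9-dienoate | COC(=O)[C@H](C)[C@H](O[Si](CC)(CC)CC)C/C=C(\C)CC/C=C(\C)CCC1=C(C)C(=O)CCC1(C)C
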